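**Strategy**

Everything rests on disconnecting the pyranone ring at C4a–C4 and O2–C3, leaving a benzoic acid in which chlorine (C5) and both oxygens (C6, C8) are already in place. The key step exploits the benzenoid ring's substitution: of the two carbons flanking C8a, C8 is oxygenated, so C4a–H next to C5–Cl is the single site open to carboxylate-directed metalation. In one operation a rhodium catalyst couples this acid with a keto sulfoxonium ylide (C–H cleavage, carbene insertion, cyclodehydration) and closes the lactone ring. The ylide partner already carries the 2,3-cis-2,5-trans oxolane with its three stereocentres, the C3' silyl ether and the E,E-diene.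

Key step: step 13

Numbering: isocoumarin C1–C8a with ring oxygen O2; oxolane O1', C2'–C5'; diene C1''–C4'' counted from C2'.
Assumption: compounds 2, 5 (as its hexane solution) and 20 are purchased.

**Route**

Step 1
Reactants: 1 ethyl (S)-3-hydroxybutanoate; 2 allyl 2,2,2-trichloroacetimidate
Product: 3 ethyl (S)-3-(allyloxy)butanoate
Conditions: TfOH (5 mol%), cyclohexane/CH2Cl2, 0 °C → rt
Reagents that add atoms: none
Why: Brønsted acid-catalysed O-alkylation by the trichloroacetimidate (imidate etherification) works without base, so the β-hydroxy ester neither eliminates nor undergoes retro-aldol cleavage, and the C–O bond at the stereocentre is not broken.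

Step 2
Reactants: 3 ethyl (S)-3-(allyloxy)butanoate
Product: 4 (S)-3-(allyloxy)butanoic acid
Conditions: LiOH·H2O, THF/MeOH/H2O, rt; 1 M HCl to pH 3
Reagents that add atoms: lithium hydroxide, [Li+].[OH-]
Why: Hydroxide saponification of the ethyl ester at room temperature is mild enough not to eliminate the β-allyloxy group.

Step 3
Reactants: 4 (S)-3-(allyloxy)butanoic acid; 5 (trimethylsilyl)diazomethane
Product: 7 (S)-4-(allyloxy)-1-diazopentan-2-one, via acid chloride 6 (not isolated)
Conditions: (COCl)2, DMF (cat.), CH2Cl2, 0 °C → rt, evaporate; 5 (2 equiv), THF/MeCN, 0 °C → rt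
Reagents that add atoms: oxalyl chloride, ClC(=O)C(=O)Cl (chlorine of 6)
Why: Acid chloride formation followed by C-acylation of (trimethylsilyl)diazomethane with loss of chlorotrimethylsilane (Arndt–Eistert-type diazoketone synthesis) gives the diazoketone without handling diazomethane.

Step 4
Reactants: 7 (S)-4-(allyloxy)-1-diazopentan-2-one
Product: 8 (2S,5S)-2-allyl-5-methyloxolan-3-one
Conditions: Cu(acac)2 (5 mol%), THF, reflux, slow addition of 7
Reagents that add atoms: none
Why: Copper carbenoid formation, attack of the ether oxygen to a five-membered allyloxonium ylide and suprafacial [2,3]-sigmatropic shift (tandem oxonium ylide formation–rearrangement) form O1'–C2' and the C2'–allyl bond; the allyl group sits on oxygen anti to the C5' methyl and is passed to the same face of C2', which should set C2' (S) in the 2,5-trans relationship.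

Step 5
Reactants: 8 (2S,5S)-2-allyl-5-methyloxolan-3-one
Product: 9 (2S,3S,5S)-2-allyl-5-methyloxolan-3-ol
Conditions: LiBH(s-Bu)3, THF, −78 °C; H2O
Reagents that add atoms: none
Why: Hydride transfer from the bulky borohydride occurs on the carbonyl face opposite to the adjacent C2' allyl group (steric approach control), so the new C3' carbinol (S) should be cis to the C2' substituent.

Step 6
Reactants: 9 (2S,3S,5S)-2-allyl-5-methyloxolan-3-ol
Product: 10 tert-butyl{[(2S,3S,5S)-2-allyl-5-methyloxolan-3-yl]oxy}dimethylsilane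
Conditions: TBSCl, imidazole, DMF, rt
Reagents that add atoms: tert-butyldimethylsilyl chloride, CC(C)(C)[Si](C)(C)Cl
Why: Imidazole-promoted silylation of the secondary alcohol (Corey protocol) masks C3'–OH for the base and oxidant steps that follow.

Step 7
Reactants: 10 tert-butyl{[(2S,3S,5S)-2-allyl-5-methyloxolan-3-yl]oxy}dimethylsilane
Product: 11 tert-butyldimethyl{[(2S,3S,5S)-5-methyl-2-[(E)-prop-1-en-1-yl]oxolan-3-yl]oxy}silane
Conditions: RuHCl(CO)(PPh3)3 (5 mol%), toluene, 80 °C
Reagents that add atoms: none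
Why: Ruthenium hydride addition–β-hydride elimination moves the terminal double bond by one position to the more stable internal E-alkene (olefin isomerisation), the standard prelude to cleaving a C-allyl oxacycle to its C-formyl derivative.

Step 8
Reactants: 11 tert-butyldimethyl{[(2S,3S,5S)-5-methyl-2-[(E)-prop-1-en-1-yl]oxolan-3-yl]oxy}silane
Product: 13 (2R,3S,5S)-3-[(tert-butyldimethylsilyl)oxy]-5-methyloxolane-2-carbaldehyde, via ozonide 12 (not isolated)
Conditions: O3, CH2Cl2, −78 °C; PPh3, −78 °C → rt; crude aldehyde used directly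
Reagents that add atoms: ozone, [O-][O+]=O
Why: Ozonolysis with reductive work-up (Criegee mechanism through the secondary ozonide) cleaves the only alkene under neutral conditions at low temperature, so the α-alkoxy aldehyde should form without epimerisation at C2'.

Step 9
Reactants: 13 (2R,3S,5S)-3-[(tert-butyldimethylsilyl)oxy]-5-methyloxolane-2-carbaldehyde; 14 triethyl 4-phosphonocrotonate
Product: 15 ethyl (2E,4E)-5-[(2S,3S,5S)-3-{[tert-butyl(dimethyl)silyl]oxy}-5-methyloxolan-2-yl]penta-2,4-dienoate
Conditions: LiN(SiMe3)2, THF, −78 → 0 °C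
Reagents that add atoms: none
Why: Vinylogous Horner–Wadsworth–Emmons olefination: the lithiated phosphonocrotonate reacts through its α-carbon at low temperature, where the stabilised, weakly basic anion should not epimerise C2', and gives the new C1''=C2'' bond with E geometry.

Step 10
Reactants: 15 ethyl (2E,4E)-5-[(2S,3S,5S)-3-{[tert-butyl(dimethyl)silyl]oxy}-5-methyloxolan-2-yl]penta-2,4-dienoate
Product: 16 (2E,4E)-5-[(2S,3S,5S)-3-{[tert-butyl(dimethyl)silyl]oxy}-5-methyloxolan-2-yl]penta-2,4-dienoic acid
Conditions: LiOH·H2O, THF/MeOH/H2O, rt; 1 M HCl to pH 4, 0 °C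
Reagents that add atoms: lithium hydroxide, [Li+].[OH-]
Why: Saponification of the ethyl ester; the dienoate is a poor Michael acceptor for hydroxide and the secondary TBS ether withstands LiOH at room temperature.

Step 11
Reactants: 16 (2E,4E)-5-[(2S,3S,5S)-3-{[tert-butyl(dimethyl)silyl]oxy}-5-methyloxolan-2-yl]penta-2,4-dienoic acid; 17 trimethylsulfoxonium iodide
Product: 19 (3E,5E)-6-[(2S,3S,5S)-3-{[tert-butyl(dimethyl)silyl]oxy}-5-methyloxolan-2-yl]-1-[dimethyl(oxo)-λ6-sulfanylidene]hexa-3,5-dien-2-one, via dienoyl chloride 18 (not isolated)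
Conditions: Me2C=C(Cl)NMe2, CH2Cl2, 0 °C → rt, evaporate, take up in THF; add to the methylide from 17 (3.2 equiv) and KOtBu (3 equiv), THF, reflux then −20 → 0 °C
Reagents that add atoms: 1-chloro-N,N,2-trimethylprop-1-en-1-amine, CC(C)=C(Cl)N(C)C (chlorine of 18)
Why: Neutral acid chloride formation with the α-chloroenamine avoids HCl, and C-acylation of the Corey–Chaykovsky methylide, whose second equivalent deprotonates the acylated salt, gives the keto ylide; attack at the acyl chloride carbon is much faster than conjugate addition, which is how alkenyl keto sulfoxonium ylides are normally made.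

Step 12
Reactants: 20 5-chloro-2,4-dihydroxybenzoic acid
Product: 22 5-chloro-2,4-bis(methoxymethoxy)benzoic acid, via methoxymethyl ester 21 (not isolated)
Conditions: NaH (3.3 equiv), MOMCl (3.5 equiv), DMF, 0 °C → rt; then 2 M NaOH, MeOH, rt; 1 M HCl to pH 4, 0 °C
Reagents that add atoms: chloromethyl methyl ether, COCCl; sodium hydroxide, [Na+].[OH-]
Why: Exhaustive Williamson-type alkylation of the carboxylate and both phenoxides with MOMCl is followed by hydroxide cleavage of the acetal ester alone, since aryl MOM ethers are stable to base.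

Step 13
Reactants: 22 5-chloro-2,4-bis(methoxymethoxy)benzoic acid; 19 (3E,5E)-6-[(2S,3S,5S)-3-{[tert-butyl(dimethyl)silyl]oxy}-5-methyloxolan-2-yl]-1-[dimethyl(oxo)-λ6-sulfanylidene]hexa-3,5-dien-2-one
Product: 24 3-{(1E,3E)-4-[(2S,3S,5S)-3-{[tert-butyl(dimethyl)silyl]oxy}-5-methyloxolan-2-yl]buta-1,3-dien-1-yl}-5-chloro-6,8-bis(methoxymethoxy)-1H-isochromen-1-one, via keto acid 23 (not isolated)
Conditions: [Cp*RhCl2]2 (5 mol%), AgOAc (20 mol%), NaOAc (1 equiv), 4 Å MS, DCE, 80 °C
Reagents that add atoms: none
Why: Acetate-assisted concerted metalation–deprotonation, directed by the rhodium-bound carboxylate of 22, cleaves the one ortho C–H (future C4a, beside C5–Cl) to a five-membered rhodacycle; the ylide carbon of 19 then binds rhodium, DMSO departs to leave a rhodium carbene, and 1,1-migratory insertion with protodemetalation forms C4a–C4 as the aryl-CH2 dienyl ketone 23 and returns the trivalent rhodium catalyst without an external oxidant. The closest known reaction type is the rhodium- or ruthenium-catalysed annulation of benzoic acids with aryl and alkyl keto sulfoxonium ylides to 3-substituted isocoumarins (C–H acylmethylation followed by cyclocondensation); the conjugated dienoyl ylide is a demanding member of that class. The pyranone ring closes by 6-exo-trig addition of the carboxyl oxygen to the ketone carbonyl (O2–C3) and loss of water, driven by formation of the enol lactone conjugated with arene and diene. No stereocentre is created: C2', C3' and C5' are remote from the reacting atoms and the E,E-diene is not engaged. Site selectivity is not a choice because C8 carries OMOM, and chemoselectivity for carbene transfer over conjugate addition of the aryl–rhodium species relies on the ylide carbon being the nucleophilic, metal-binding site of 19 and on the push–pull keto ylide making its diene a poor Michael acceptor; the acetate buffer should preserve the MOM and TBS ethers.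

Step 14
Reactants: 24 3-{(1E,3E)-4-[(2S,3S,5S)-3-{[tert-butyl(dimethyl)silyl]oxy}-5-methyloxolan-2-yl]buta-1,3-dien-1-yl}-5-chloro-6,8-bis(methoxymethoxy)-1H-isochromen-1-one
Product: 25 5-chloro-6,8-dihydroxy-3-{(1E,3E)-4-[(2S,3S,5S)-3-hydroxy-5-methyloxolan-2-yl]buta-1,3-dien-1-yl}-1H-isochromen-1-one
Conditions: HCl (1.25 M in MeOH), MeOH/THF, 0 °C → rt
Reagents that add atoms: none
Why: Acid-catalysed acetal exchange with methanol removes both aryl MOM ethers and the same medium solvolyses the secondary silyl ether (global acidic methanolysis), while lactone, chloride and stereocentres are not engaged.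

**Compound list**

1 | ethyl (S)-3-hydroxybutanoate | C[C@H](O)CC(=O)OCC | starting material
2 | allyl 2,2,2-trichloroacetimidate | C=CCOC(=N)C(Cl)(Cl)Cl | starting material
3 | ethyl (S)-3-(allyloxy)butanoate | C[C@H](OCC=C)CC(=O)OCC | intermediate
4 | (S)-3-(allyloxy)butanoic acid | C[C@H](OCC=C)CC(=O)O | intermediate
5 | (trimethylsilyl)diazomethane | C[Si](C)(C)C=[N+]=[N-] | starting material
6 | (S)-3-(allyloxy)butanoyl chloride | C[C@H](OCC=C)CC(=O)Cl | intermediate
7 | (S)-4-(allyloxy)-1-diazopentan-2-one | C[C@H](OCC=C)CC(=O)C=[N+]=[N-] | intermediate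
8 | (2S,5S)-2-allyl-5-methyloxolan-3-one | C[C@H]1CC(=O)[C@H](CC=C)O1 | intermediate
9 | (2S,3S,5S)-2-allyl-5-methyloxolan-3-ol | C[C@H]1C[C@H](O)[C@H](CC=C)O1 | intermediate
10 | tert-butyl{[(2S,3S,5S)-2-allyl-5-methyloxolan-3-yl]oxy}dimethylsilane | C[C@H]1C[C@H](O[Si](C)(C)C(C)(C)C)[C@H](CC=C)O1 | intermediate
11 | tert-butyldimethyl{[(2S,3S,5S)-5-methyl-2-[(E)-prop-1-en-1-yl]oxolan-3-yl]oxy}silane | C[C@H]1C[C@H](O[Si](C)(C)C(C)(C)C)[C@H](/C=C/C)O1 | intermediate
12 | 3-[(2R,3S,5S)-3-{[tert-butyl(dimethyl)silyl]oxy}-5-methyloxolan-2-yl]-5-methyl-1,2,4-trioxolane (ozonide, mixture at the trioxolane carbons) | C[C@H]1C[C@H](O[Si](C)(C)C(C)(C)C)[C@H](C2OOC(C)O2)O1 | intermediate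
13 | (2R,3S,5S)-3-[(tert-butyldimethylsilyl)oxy]-5-methyloxolane-2-carbaldehyde | C[C@H]1C[C@H](O[Si](C)(C)C(C)(C)C)[C@H](C=O)O1 | intermediate
14 | triethyl 4-phosphonocrotonate | CCOC(=O)/C=C/CP(=O)(OCC)OCC | starting material
15 | ethyl (2E,4E)-5-[(2S,3S,5S)-3-{[tert-butyl(dimethyl)silyl]oxy}-5-methyloxolan-2-yl]penta-2,4-dienoate | C[C@H]1C[C@H](O[Si](C)(C)C(C)(C)C)[C@H](/C=C/C=C/C(=O)OCC)O1 | intermediate
16 | (2E,4E)-5-[(2S,3S,5S)-3-{[tert-butyl(dimethyl)silyl]oxy}-5-methyloxolan-2-yl]penta-2,4-dienoic acid | C[C@H]1C[C@H](O[Si](C)(C)C(C)(C)C)[C@H](/C=C/C=C/C(=O)O)O1 | intermediate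
17 | trimethylsulfoxonium iodide | C[S+](C)(C)=O.[I-] | starting material
18 | (2E,4E)-5-[(2S,3S,5S)-3-{[tert-butyl(dimethyl)silyl]oxy}-5-methyloxolan-2-yl]penta-2,4-dienoyl chloride | C[C@H]1C[C@H](O[Si](C)(C)C(C)(C)C)[C@H](/C=C/C=C/C(=O)Cl)O1 | intermediate
19 | (3E,5E)-6-[(2S,3S,5S)-3-{[tert-butyl(dimethyl)silyl]oxy}-5-methyloxolan-2-yl]-1-[dimethyl(oxo)-λ6-sulfanylidene]hexa-3,5-dien-2-one | C[C@H]1C[C@H](O[Si](C)(C)C(C)(C)C)[C@H](/C=C/C=C/C(=O)C=S(C)(C)=O)O1 | intermediate
20 | 5-chloro-2,4-dihydroxybenzoic acid | OC(=O)c1cc(Cl)c(O)cc1O | starting material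
21 | methoxymethyl 5-chloro-2,4-bis(methoxymethoxy)benzoate | COCOC(=O)c1cc(Cl)c(OCOC)cc1OCOC | intermediate
22 | 5-chloro-2,4-bis(methoxymethoxy)benzoic acid | OC(=O)c1cc(Cl)c(OCOC)cc1OCOC | intermediate
23 | 3-chloro-4,6-bis(methoxymethoxy)-2-{(3E,5E)-6-[(2S,3S,5S)-3-{[tert-butyl(dimethyl)silyl]oxy}-5-methyloxolan-2-yl]-2-oxohexa-3,5-dien-1-yl}benzoic acid | C[C@H]1C[C@H](O[Si](C)(C)C(C)(C)C)[C@H](/C=C/C=C/C(=O)Cc2c(Cl)c(OCOC)cc(OCOC)c2C(=O)O)O1 | intermediate
24 | 3-{(1E,3E)-4-[(2S,3S,5S)-3-{[tert-butyl(dimethyl)silyl]oxy}-5-methyloxolan-2-yl]buta-1,3-dien-1-yl}-5-chloro-6,8-bis(methoxymethoxy)-1H-isochromen-1-one | C[C@H]1C[C@H](O[Si](C)(C)C(C)(C)C)[C@H](/C=C/C=C/c2cc3c(Cl)c(OCOC)cc(OCOC)c3c(=O)o2)O1 | intermediate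
25 | 5-chloro-6,8-dihydroxy-3-{(1E,3E)-4-[(2S,3S,5S)-3-hydroxy-5-methyloxolan-2-yl]buta-1,3-dien-1-yl}-1H-isochromen-1-one | C[C@H]1C[C@H](O)[C@H](/C=C/C=C/c2cc3c(Cl)c(O)cc(O)c3c(=O)o2)O1 | target

**Step count**

Total: 14 steps. Longest linear sequence: 13 steps (steps 1–11, 13 and 14); step 12 is a one-step side branch.

**Steps most likely to fail**

1. Step 13. The aryl–rhodium intermediate may add in a conjugate (1,4 or 1,6) sense to the dienone of 19, or the diene may bind the metal and stall carbene formation, so that the acylmethylation does not proceed cleanly. Thermal loss of a MOM group during cyclodehydration is a secondary concern.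
Fallback, setting out from 22 and 13 and returning at 24: the C–H annulation is kept, but with an ylide of the non-conjugated alkyl class for which it is established, and the diene is added afterwards by olefination. Acid 22 is annulated under the step 13 catalyst with 3-[(tert-butyldimethylsilyl)oxy]-1-[dimethyl(oxo)-λ6-sulfanylidene]propan-2-one F1, prepared from methyl (tert-butyldimethylsilyloxy)acetate and dimethylsulfoxonium methylide. This should give 3-(silyloxymethyl)isocoumarin F2. Bu4NF/AcOH in THF should free 3-(hydroxymethyl)isocoumarin F3, CBr4/PPh3 should give 3-(bromomethyl)isocoumarin F4, and P(OEt)3 at 110 °C (Michaelis–Arbuzov) the isocoumarin-3-ylmethyl phosphonate F5. In parallel, aldehyde 13 and Ph3P=CHCHO (toluene, 60 °C) should give the oxolanyl enal F6. Horner–Wadsworth–Emmons olefination of F5 (LiN(SiMe3)2, THF, −78 → 0 °C) with F6 forms the C3''=C4'' bond with E geometry and arrives at 24.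

2. Step 11. The strongly basic, nucleophilic methylide may attack the diene termini of the acyl chloride (conjugate addition and cyclopropanation) or deprotonate it vinylogously, instead of substituting cleanly at the acyl carbon. The acid chloride may also degrade before it is consumed.
Fallback, setting out from 16 and returning at 19: activation is separated from acylation by isolating a milder, storable acyl donor. Acid 16 with EDC·HCl, 4-nitrophenol and DMAP (cat.) in CH2Cl2 should give 4-nitrophenyl dienoate F7. F7 is added slowly at −20 °C to the preformed methylide in THF. This aryl active-ester protocol is the one used for base-sensitive α-amino acid keto sulfoxonium ylides; the lower electrophilicity of the diene carbons and the inverse, slow addition should favour substitution at the ester carbonyl and deliver 19.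

3. Step 14. Under protic acid the doubly allylic C2'–O1' bond may ionise, leading to solvolytic opening of the oxolane or epimerisation at C2', while the C6 MOM ether beside chlorine cleaves only slowly.
Fallback, setting out from 24 and returning at 25: the groups are removed in two aprotic stages. Bu4NF/AcOH (THF, 0 °C → rt) should remove the silyl group to give the bis-MOM alcohol F8. ZnBr2 with n-PrSH in CH2Cl2 at 0 °C should then cleave both aryl MOM ethers within minutes, the thiol trapping the methoxymethyl cation, to give 25.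

**Further compounds**

F1 | step 13 | 3-[(tert-butyldimethylsilyl)oxy]-1-[dimethyl(oxo)-λ6-sulfanylidene]propan-2-one | CC(C)(C)[Si](C)(C)OCC(=O)C=S(C)(C)=O
F2 | step 13 | 3-{[(tert-butyldimethylsilyl)oxy]methyl}-5-chloro-6,8-bis(methoxymethoxy)-1H-isochromen-1-one | CC(C)(C)[Si](C)(C)OCc1cc2c(Cl)c(OCOC)cc(OCOC)c2c(=O)o1
F3 | step 13 | 5-chloro-3-(hydroxymethyl)-6,8-bis(methoxymethoxy)-1H-isochromen-1-one | OCc1cc2c(Cl)c(OCOC)cc(OCOC)c2c(=O)o1
F4 | step 13 | 3-(bromomethyl)-5-chloro-6,8-bis(methoxymethoxy)-1H-isochromen-1-one | BrCc1cc2c(Cl)c(OCOC)cc(OCOC)c2c(=O)o1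
F5 | step 13 | diethyl {[5-chloro-6,8-bis(methoxymethoxy)-1-oxo-1H-isochromen-3-yl]methyl}phosphonate | CCOP(=O)(Cc1cc2c(Cl)c(OCOC)cc(OCOC)c2c(=O)o1)OCC
F6 | step 13 | (E)-3-[(2S,3S,5S)-3-{[tert-butyl(dimethyl)silyl]oxy}-5-methyloxolan-2-yl]prop-2-enal | C[C@H]1C[C@H](O[Si](C)(C)C(C)(C)C)[C@H](/C=C/C=O)O1
F7 | step 11 | 4-nitrophenyl (2E,4E)-5-[(2S,3S,5S)-3-{[tert-butyl(dimethyl)silyl]oxy}-5-methyloxolan-2-yl]penta-2,4-dienoate | C[C@H]1C[C@H](O[Si](C)(C)C(C)(C)C)[C@H](/C=C/C=C/C(=O)Oc2ccc(cc2)[N+](=O)[O-])O1
F8 | step 14 | 5-chloro-3-{(1E,3E)-4-[(2S,3S,5S)-3-hydroxy-5-methyloxolan-2-yl]buta-1,3-dien-1-yl}-6,8-bis(methoxymethoxy)-1H-isochromen-1-one | C[C@H]1C[C@H](O)[C@H](/C=C/C=C/c2cc3c(Cl)c(OCOC)cc(OCOC)c3c(=O)o2)O1
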